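The time of each reading in the west run lets us turn percentages into a pseudo-first-order constant: between two readings, the logarithm of the ratio of unconverted starting material, divided by the time between them.

- west: starting material 0.35 M; gas phase 34 mM (held); catalyst 0.35 mol%; run made earlier
- flask: starting material 0.35 M; gas phase 34 mM (held); catalyst 0.23 mol%; time 15 d

- west (time / d: target / %): 0.250: 7.0; 0.417: 11.1; 0.625: 17.9; 1.04: 30.1; 1.67: 46.5; 3.00: 72.4

(readings scatter by 0.3 percentage points)

- at the start none of the gas phase is in solution
- no earlier run changes the charge of catalyst; that part of a forecast is a guess

* time up to 15 d at which target stands highest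
* the amount of target, in percent of the starting material charged, at that time

| West run, from | to | constant |
|---|---|---|
| start | 0.417 d | 0.282 d⁻¹ |
| 0.417 d | 1.04 d | 0.386 d⁻¹ |
| 1.04 d | 1.67 d | 0.424 d⁻¹ |
| 1.67 d | 3.00 d | 0.498 d⁻¹ |

Reading down the column, the constant climbs in every row, which suits a flask that starts with no gas in solution. It has not stopped climbing at the last row, so we take that row as our reading.

Scaling it by loading, which is a guess, gives the flask a making constant κ, the rate of target formation per c(starting material), of 0.327 d⁻¹.

With no loss of target, that gives us 99.3% at 15 d. But suppose target is lost with a first-order constant k, and κ holds steady. Dividing the rate of loss by the rate of making removes time and leaves x = k/κ. Target then peaks where c(starting material)/c(target) equals x, at a fraction x^(x/(one minus x)) of the charge. We read no value of k from the table, where any loss of target would lie under the climbing constant.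

The forecast gives 98% at 15 d, with “target should still be creeping upward”.

The flask peaks at 88.5% at 8.09 d. At 15.0 d it makes target more slowly than it uses it up, at 0.0197 times that rate.

    gas phase ⇌ dissolved gas, rate k1*(csat - [dissolved gas]) (kL = 0.00390 min⁻¹)
    starting material + dissolved gas + catalyst → catalyst + target (k = 15.0 M⁻² min⁻¹)
    target → over-reaction product (k = 1.20 × 10⁻⁵ min⁻¹)

In the flask, the loss constant 0.0173 d⁻¹ is slower than κ, so x is 0.0528 and the rule gives a peak of 84.9%, against the 88.5% above. In the neighbour flask, at 0.58 mol%, κ scaled by loading makes x 0.0210, the rule gives 92.1%, and that flask's best is 93.3%.

All runs come from a simulation from invented constants; the scatter is artificial.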